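The ratio of protic impurity to starting material, c(protic impurity)/c(starting material), is where the flask parts from Friday's run: 5.00% against 7.60%, with the same charge of starting material, the same feed and the same equivalents of partner.

| flask | starting material | partner | protic impurity | remark | time |
|---|---|---|---|---|---|
| Monday's | 0.025 M (fed, over 2.5 d) | 1.1 equiv | 2.5 mM | run made earlier; the fed solution adds 0.50 times the starting volume |  |
| Tuesday's | 0.038 M (fed, over 2.5 d) | 1.1 equiv | 2.5 mM | run made earlier; the fed solution adds 0.50 times the starting volume |  |
| Friday's | 0.050 M (fed, over 2.5 d) | 1.1 equiv | 3.8 mM | run made earlier; the fed solution adds 0.50 times the starting volume |  |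
| flask | 0.050 M (fed, over 2.5 d) | 1.10 equiv | 2.50 mM | the fed solution adds 0.50 times the starting volume | 12 d |

- Monday's (time / d: target / %): 1.25: 1.9; 2.50: 2.8; 6.00: 8.6; 15.0: 6.2
- Tuesday's (time / d: target / %): 1.67: 3.3; 5.00: 10.1; 10.0: 9.9; 15.0: 8.3
- Friday's (time / d: target / %): 4.00: 9.4; 8.00: 8.7; 10.0: 9.9; 15.0: 7.5

(readings scatter by 1 percentage point)

- amount of target in percent of the starting material charged, at 30 h, 4.0 d, 8.0 d and 12 d

- charges are per starting volume, the dose included; the dosed solution carries all of it
- percentages count the whole charge, also what has not yet gone in

We keep the books of the flask in equivalents of partner per starting material, taking it as our own assumption that each protic impurity consumes one partner. The flask is charged with 1.10 equiv. The first entry is the impurity's share, and what remains after it, 1.05 equiv, we call the cover: partner available per starting material charged. The second entry is one equivalent for the starting material itself. The cover stands above one, so starting material is the limiting reagent, and the books close with 0.0500 equiv of partner unspent. Friday's books give a cover of 1.02. Both covers exceed one, so in both the impurity draws on the surplus and leaves the starting material's equivalent untouched.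

We therefore expect no gain in target over Friday's run and take its course across: its readings of 9.4% at 4.0 d and 8.7% at 8.0 d, and about 8.94% at 12 d, interpolated between its readings at 10.0 d and 15.0 d. Friday's run has no reading before 4.00 d, so we give no number for 30 h.

The forecast gives 3%, 9.5%, 10.5% and 9.3%, and it says: “The flask should therefore resemble Friday's run, slightly better”. It stands above our reckoning at 8.0 d.

The flask gives 2.50%, 9.96%, 10.6% and 9.45%, within the forecast's tolerance, on this mechanism:

    starting material + partner → intermediate + released group (k = 1.10 × 10⁻⁴ L mol⁻¹ s⁻¹)
    target ⇌ isomer of the product B (K = 1.50, k = 1.50 × 10⁻⁵ s⁻¹)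
    partner + protic impurity → quenched reagent (k = 0.00130 L mol⁻¹ s⁻¹)
    intermediate ⇌ isomer of the product A (K = 88.0, k = 1.20 × 10⁻⁵ s⁻¹)
    intermediate ⇌ target (K = 2.60, k = 1.90 × 10⁻⁵ s⁻¹)

In the flask the protic impurity stands at 0% of its charge by 2.50 d, and its step with partner makes no difference to the target that a reading could show. At 12.0 d the flask holds 23% of its partner and 20% of its starting material; counted in equivalents, the gap between them is 0.0500 equiv, beside the 0.0500 equiv that the cover gave. Monday's run has a cover of 1.00, partner and starting material level, and it read 8.6% of target at 6.00 d.

The earlier runs and the new flask were computed on assumed constants; the scatter is artificial.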